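Readings and results are calculated from invented constants.

In the first 0.333 h of the north-east run no Tgt shows, so the curve starts flat: at the start none of Oth is in solution.

common to all: Oth 20 mM (held); Ctl 0.50 mM
- north-east: Sub 0.070 M; run made earlier
- south-west: Sub 0.11 M; run made earlier
- flask: Sub 0.050 M; time 4.0 h

- north-east (time / h: Tgt / %): 0.200: 0; 0.333: 0; 0.667: 3.8; 1.33: 6.4; 2.50: 15.4
- south-west (time / h: Tgt / %): 0.500: 1.4; 1.00: 6.2; 1.33: 6.3; 2.00: 8.9; 2.50: 11.2

(scatter of a reading: 1 percentage point)

- at the start none of Oth is in solution
- Oth2 is what Oth becomes in solution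

- maple: doubling the amount of Ctl, all else as stated
- alder: doubling the transfer coefficient of Oth, all else as stated
- larch: doubling the saturation concentration of Oth, all else as stated

- Tgt at 4.0 h, in percent of the Sub charged
- concentration of Oth2 in solution at 2.0 h, in percent of saturation
- the change that raises the amount of Tgt at 4.0 h, in percent of the Sub charged most ("none" if none brings more than 2 percentage points) (maple / alder / larch / none)
- amount of Tgt at 4.0 h, in percent of the Sub charged, after larch

I count Tgt in molar terms. At 2.50 h the north-east run holds 10.8 mM and the south-west run 12.3 mM, a ratio of 1.14 against 1.57 in Sub. I therefore take two steps in series, both first order in Oth2: transfer with coefficient kL, driven by the gap to the saturation concentration c*, and consumption with a pseudo-first-order coefficient k′, proportional to Sub and to Ctl.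

My carried quantity is the hand-over number G = kL/k′. In this two-step reckoning Tgt forms at kL·c*/(1+G), Oth2 levels at G/(1+G) of saturation, and control crosses at G = 1: below it transfer has the smaller coefficient, above it consumption. The two amounts give G = 0.524 for the north-east run. Its last two readings give a slope of 5.38 mM h⁻¹, hence kL = 0.410 h⁻¹. Both are readings and carry the scatter.

Scaled to this flask, the hand-over number is G = 0.733, below the crossing. The curve leaves zero slope, bends over a time 1/(kL+k′) = 1.03 h, and straightens at 4.73 mM h⁻¹, with Oth2 heading for 42.3%. I reckon Oth2 at 36.2% of saturation at 2.0 h and Tgt at 28.3% at 4.0 h. In my reckoning larch leaves G unchanged and doubles the curve to 56.6%, while alder multiplies the rate by 1.41 and maple by 1.27.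

The forecast gives 33% for Tgt, 15% for Oth2, larch as the best change and 58% after it, on the ground that “Oth2 is consumed almost as it dissolves”; it shares my choice of change and differs from my figure for Oth2.

The flask gives 24.2%, 33.2% and larch, which raises Tgt by 15 percentage points to 39.3%.

    Oth ⇌ Oth2, rate k1*(csat - [Oth2]) (kL = 0.450 h⁻¹)
    Sub + Oth2 + Ctl ⇌ Ctl + Tgt (K = 47.0 M⁻¹, k = 82000 M⁻² h⁻¹)
    Sub + Tgt → Sub.Tgt (k = 1.80 M⁻¹ h⁻¹)
    Oth2 + Ctl ⇌ Oth2.Ctl, settled at all times (K = 55.0 M⁻¹)

The forecast and the flask part on Oth2, which stands at 33.2% of saturation at 2.0 h and at 52.2% at 4.00 h, past my level of 42.3%. The neighbouring flask, charged with 2.0 × 10⁻⁴ M of Ctl and otherwise the same, has G = 1.83 in my reckoning, above the crossing. The same reckoning sets its Oth2 level at 64.7% and its rate at 0.612 of the flask's. In the neighbouring flask, Oth2 stands at 58.1% of saturation at 4.00 h, and Tgt reaches 18.4%, which is 0.760 of the flask's 24.2%.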